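**Retrosynthetic overview**
1. 24 ⇐ 16. The C15 acid (allylic oxidation of the isopropenyl methyl), the C8 tiglate, the C11=C13 methylene and the axial C8 alcohol are added last to the bicyclic keto lactone 16.
2. 16 ⇐ 10 + succinic anhydride 11 in one flask. C8–C9 forms by acylation of a C9 organolithium, then C6–C7 by aldol closure. The cyclohexane ring closes first and the γ-lactone ring (C6–O–C12) directly after it.
3. Enabling feature: C8–C7–C11–C12, shared by the cyclohexane and the lactone ring, is an intact succinyl chain. The oxygens on C6 and C8 flank C7 in a 1,3 (aldol) pattern. C9 is a CH2 on the quaternary C10, so its carbanion has nothing to eliminate and could reach C6 only through a four-membered ring.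
4. 10 ⇐ 3. The vicinal pair C5 (isopropenyl) / C10 (methyl, vinyl, CH2Cl) is the retron of an Ireland–Claisen rearrangement of an E-allylic senecioate, run under a chiral boron controller.

Key step: step 8

Remark on numbering: elemane numbering is used. The ring is C5–C10. C1=C2 is the vinyl group and C14 the methyl group on C10. C3=C4(C15) sits on C5. The lactone is C6–O–C12(=O)–C11(=C13)–C7.
Assumption: the (R,R)-configured boron controller is taken to deliver the (2S,3S)-acid 7. If the sense of induction is the opposite, its equally accessible (S,S)-enantiomer is used and nothing else changes.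

Step 1
Reactants: 1 prenol (3-methylbut-2-en-1-ol); 2 3-methylbut-2-enoyl chloride
Product: 3 prenyl senecioate (3-methylbut-2-en-1-yl 3-methylbut-2-enoate)
Conditions: pyridine, CH2Cl2, 0 °C → rt
Reagents that add atoms: none
Why: Esterification of a primary allylic alcohol by an acid chloride, with pyridine instead of a trialkylamine so that the acyl part should stay conjugated; no stereocentre is formed.

Step 2
Reactants: 3 prenyl senecioate
Product: 4 (E)-4-hydroxy-3-methylbut-2-en-1-yl 3-methylbut-2-enoate
Conditions: SeO2 (cat.), t-BuOOH, CH2Cl2, 0 °C → rt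
Reagents that add atoms: tert-butyl hydroperoxide, CC(C)(C)OO
Why: Riley allylic oxidation (ene reaction, then [2,3]-sigmatropic shift) should attack the electron-rich trisubstituted alkene rather than the conjugated one and oxidise the methyl group trans to the chain, which fixes the E geometry that step 4 needs.

Step 3
Reactants: 4 (E)-allylic alcohol
Product: 5 (E)-4-chloro-3-methylbut-2-en-1-yl 3-methylbut-2-enoate
Conditions: N-chlorosuccinimide, Me2S, CH2Cl2, −20 → 0 °C
Reagents that add atoms: N-chlorosuccinimide, O=C1CCC(=O)N1Cl
Why: Corey–Kim chlorination displaces the alkoxysulfonium salt of the primary allylic alcohol by SN2, so neither the position nor the E geometry of the alkene should change.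

Step 4
Reactants: 5 (E)-allylic chloride ester
Product: 7 (2S,3S)-3-(chloromethyl)-3-methyl-2-(prop-1-en-2-yl)pent-4-enoic acid, via boron dienolate 6 (not isolated)
Conditions: (R,R)-2-bromo-4,5-diphenyl-1,3-bis{[3,5-bis(trifluoromethyl)phenyl]sulfonyl}-1,3,2-diazaborolidine (1.2 equiv), Et3N, toluene–hexane, −78 °C, then −20 °C; aqueous work-up
Reagents that add atoms: none
Why: Enantioselective Ireland–Claisen rearrangement: the boron-complexed s-trans senecioate is deprotonated at a γ-methyl group to the E(O) boron dienolate 6, which rearranges through a chair with the chloromethyl group (trans on the E alkene) equatorial and the isopropenyl group axial, so that alkene and enolate geometry fix the relative configuration of C5 and C10 and the C2-symmetric sulfonamide controller, by shielding one enolate face, fixes the absolute one.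

Step 5
Reactants: 7 acid
Product: 8 (2S,3S)-3-(chloromethyl)-3-methyl-2-(prop-1-en-2-yl)pent-4-en-1-ol
Conditions: LiAlH4, Et2O, 0 °C → rt; aqueous work-up
Reagents that add atoms: none
Why: Hydride reduction of a carboxylic acid; the neopentyl-type C–Cl bond is shielded from SN2 hydride attack and both stereocentres are untouched.

Step 6
Reactants: 8 alcohol
Product: 9 (2S,3S)-3-(chloromethyl)-3-methyl-2-(prop-1-en-2-yl)pent-4-enal
Conditions: Dess–Martin periodinane, CH2Cl2, 0 °C → rt
Reagents that add atoms: none
Why: Dess–Martin oxidation works under near-neutral conditions, which should keep the α-stereocentre C5 and the β,γ-position of the isopropenyl alkene intact.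

Step 7
Reactants: 9 aldehyde
Product: 10 (3S,4S)-3-(chloromethyl)-4-(dimethoxymethyl)-3,5-dimethylhexa-1,5-diene
Conditions: HC(OMe)3, MeOH, pyridinium p-toluenesulfonate (cat.), rt
Reagents that add atoms: trimethyl orthoformate, COC(OC)OC
Why: Acid-catalysed acetalisation with the orthoformate as methoxy donor and water scavenger masks C6 against the organolithium chemistry of step 8; the weak acid should not enolise the hindered aldehyde.

Step 8
Reactants: 10 chloro acetal; 11 succinic anhydride
Product: 16 8-oxoelema-1,3-dien-12,6α-olide, via organolithium 12 (not isolated), via keto acid acetal 13 (not isolated), via keto aldehyde acid 14 (not isolated), via aldol hydroxy acid 15 (not isolated)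
Conditions: lithium 4,4'-di-tert-butylbiphenylide (2.2 equiv), THF, −78 °C; transfer into 11 (excess), THF, −78 → −30 °C; then 1 M aq. HCl–THF, 0 °C → rt
Reagents that add atoms: water, O
Why: Two-electron reductive lithiation of the neopentyl-type C9–Cl bond gives organolithium 12, which opens succinic anhydride at one carbonyl (C8–C9 bond, the carboxylate formed shielding the ketone from a second attack); the acid quench then unmasks the C6 aldehyde, whose only six-membered option is attack by the C7 enol of the C8 ketone (C6–C7 bond), after which the C6 hydroxyl and the C12 acid lactonise. The closest known reaction types are the reductive lithiation of alkyl chlorides, ketone synthesis from organolithiums and cyclic anhydrides, the acid-catalysed aldol cyclisation of 1,5-keto aldehydes and spontaneous γ-lactonisation. The cyclohexanone closes in a 6-(enolendo)-exo-trig aldol and the lactone in a 5-exo-trig acyl substitution. C6 is controlled by C5 (Felkin–Anh attack anti to the quaternary C10 branch, the same as the chair with isopropenyl and the new oxygen equatorial) and C7 by the enol geometry (the C11 chain anti to the bulky C9 side ends equatorial), so the lactone should be trans-fused (5α-H, 6β-H, 7α-H), while C5 and C10 are carried through. The step needs chemoselectivity (no vinyl migration in the C9 radical, secured because reduction at −78 °C is far faster than 3-exo closure; no self-quench, because C9 and C6 could only form a four-membered ring) and regioselective use of the enols (the C9 enol has no ring to close), and the quaternary C10 rules out aromatisation should some dehydration occur. Lactonisation removes the aldol from the retro-aldol and dehydration equilibria.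

Step 9
Reactants: 16 keto lactone
Product: 17 8β-hydroxyelema-1,3-dien-12,6α-olide
Conditions: LiBH(s-Bu)3, THF, −78 °C; AcOH quench at −78 °C
Reagents that add atoms: none
Why: Diastereoselective ketone reduction by a bulky trialkylborohydride: in the chair locked by the trans-lactone the axial C10 methyl blocks the axial trajectory at C8, so equatorial hydride attack should give the axial 8β-alcohol, and the cold acidic quench avoids lactone migration to O8.

Step 10
Reactants: 17 hydroxy lactone
Product: 20 8β-hydroxyelema-1,3,11(13)-trien-12,6α-olide, via Mannich base 18 (not isolated), via trimethylammonium iodide 19 (not isolated)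
Conditions: LiN(SiMe3)2 (2.2 equiv), THF, −78 °C; Me2N=CH2+ I−, −78 → 0 °C; H2O; then MeI, MeOH, rt; then aq. NaHCO3, CH2Cl2
Reagents that add atoms: N,N-dimethylmethyleneiminium iodide (Eschenmoser's salt), C[N+](C)=C.[I-]
Why: α-Methylenation by Mannich reaction of the lactone enolate (alkoxide–enolate dianion) with Eschenmoser's salt, quaternisation and Hofmann-type elimination; the transient C11 centre is destroyed again and C7 has no acidifying neighbour left.

Step 11
Reactants: 20 α-methylene hydroxy lactone; 21 tigloyl chloride ((E)-2-methylbut-2-enoyl chloride)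
Product: 22 8β-tigloyloxyelema-1,3,11(13)-trien-12,6α-olide
Conditions: pyridine, 4-(dimethylamino)pyridine (cat.), CH2Cl2, 0 → 40 °C
Reagents that add atoms: none
Why: Nucleophile-catalysed acylation of the hindered axial alcohol with retention at C8; the E (tiglate) geometry comes with the reagent and is the thermodynamically preferred one.

Step 12
Reactants: 22 tiglate
Product: 23 15-oxo-8β-tigloyloxyelema-1,3,11(13)-trien-12,6α-olide
Conditions: SeO2 (1.1 equiv), 1,4-dioxane, 70 °C
Reagents that add atoms: SeO2, O=[Se]=O
Why: Riley oxidation to the enal should pick the isopropenyl group, the only electron-rich alkene with accessible allylic hydrogens (the vinyl group has none, the tiglate and the methylene lactone are electron-poor, and C5–H is screened by the quaternary C10).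

Step 13
Reactants: 23 enal
Product: 24 8β-tigloyloxyelema-1,3,11(13)-trien-12,6α-olid-15-oic acid (CNP0256928.1)
Conditions: NaClO2, NaH2PO4, 2-methylbut-2-ene, t-BuOH–H2O, 0 °C → rt
Reagents that add atoms: NaClO2, [Na+].[O-]Cl=O
Why: Pinnick oxidation converts the α-substituted acrolein into the acrylic acid under buffered conditions that spare the alkenes, both esters and all stereocentres, the scavenger alkene taking up the hypochlorous acid.

**Compound list**
1 | prenol | CC(C)=CCO | starting material
2 | 3-methylbut-2-enoyl chloride | CC(C)=CC(=O)Cl | starting material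
3 | prenyl senecioate | CC(C)=CCOC(=O)C=C(C)C | intermediate
4 | (E)-4-hydroxy-3-methylbut-2-en-1-yl 3-methylbut-2-enoate | OC/C(C)=C/COC(=O)C=C(C)C | intermediate
5 | (E)-4-chloro-3-methylbut-2-en-1-yl 3-methylbut-2-enoate | ClC/C(C)=C/COC(=O)C=C(C)C | intermediate
6 | E(O) boron dienolate of 5 on the (R,R)-diazaborolidine | C=C(C)/C=C(\OC/C=C(\C)CCl)OB1N(S(=O)(=O)c2cc(cc(c2)C(F)(F)F)C(F)(F)F)[C@H](c2ccccc2)[C@@H](c2ccccc2)N1S(=O)(=O)c1cc(cc(c1)C(F)(F)F)C(F)(F)F | intermediate
7 | (2S,3S)-3-(chloromethyl)-3-methyl-2-(prop-1-en-2-yl)pent-4-enoic acid | C=C[C@](C)(CCl)[C@H](C(C)=C)C(=O)O | intermediate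
8 | (2S,3S)-3-(chloromethyl)-3-methyl-2-(prop-1-en-2-yl)pent-4-en-1-ol | C=C[C@](C)(CCl)[C@H](C(C)=C)CO | intermediate
9 | (2S,3S)-3-(chloromethyl)-3-methyl-2-(prop-1-en-2-yl)pent-4-enal | C=C[C@](C)(CCl)[C@H](C(C)=C)C=O | intermediate
10 | (3S,4S)-3-(chloromethyl)-4-(dimethoxymethyl)-3,5-dimethylhexa-1,5-diene | C=C[C@](C)(CCl)[C@H](C(C)=C)C(OC)OC | intermediate
11 | succinic anhydride | O=C1CCC(=O)O1 | starting material
12 | C9 organolithium from 10 | C=C[C@](C)(C[Li])[C@H](C(C)=C)C(OC)OC | intermediate
13 | keto acid acetal (C8 ketone, C12 acid, C6 dimethyl acetal) | C=C[C@](C)(CC(=O)CCC(=O)O)[C@H](C(C)=C)C(OC)OC | intermediate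
14 | keto aldehyde acid | C=C[C@](C)(CC(=O)CCC(=O)O)[C@H](C(C)=C)C=O | intermediate
15 | aldol hydroxy acid (6α-OH, 7β-CH2CO2H, 8-oxo) | C=C[C@]1(C)CC(=O)[C@@H](CC(=O)O)[C@H](O)[C@H]1C(C)=C | intermediate
16 | 8-oxoelema-1,3-dien-12,6α-olide (5α-H, 6β-H, 7α-H, 10β-methyl) | C=C[C@]1(C)CC(=O)[C@H]2CC(=O)O[C@@H]2[C@H]1C(C)=C | intermediate
17 | 8β-hydroxyelema-1,3-dien-12,6α-olide | C=C[C@]1(C)C[C@@H](O)[C@H]2CC(=O)O[C@@H]2[C@H]1C(C)=C | intermediate
18 | 13-(dimethylamino) Mannich base of 17 (C11 epimers) | C=C[C@]1(C)C[C@@H](O)[C@H]2C(CN(C)C)C(=O)O[C@@H]2[C@H]1C(C)=C | intermediate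
19 | trimethylammonium iodide of 18 | C=C[C@]1(C)C[C@@H](O)[C@H]2C(C[N+](C)(C)C)C(=O)O[C@@H]2[C@H]1C(C)=C.[I-] | intermediate
20 | 8β-hydroxyelema-1,3,11(13)-trien-12,6α-olide | C=C[C@]1(C)C[C@@H](O)[C@H]2C(=C)C(=O)O[C@@H]2[C@H]1C(C)=C | intermediate
21 | tigloyl chloride | ClC(=O)/C(C)=C/C | starting material
22 | 8β-tigloyloxyelema-1,3,11(13)-trien-12,6α-olide | C=C[C@]1(C)C[C@@H](OC(=O)/C(C)=C/C)[C@H]2C(=C)C(=O)O[C@@H]2[C@H]1C(C)=C | intermediate
23 | 15-oxo-8β-tigloyloxyelema-1,3,11(13)-trien-12,6α-olide | C=C[C@]1(C)C[C@@H](OC(=O)/C(C)=C/C)[C@H]2C(=C)C(=O)O[C@@H]2[C@H]1C(=C)C=O | intermediate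
24 | 8β-tigloyloxyelema-1,3,11(13)-trien-12,6α-olid-15-oic acid (CNP0256928.1) | C=C[C@]1(C)C[C@@H](OC(=O)/C(C)=C/C)[C@H]2C(=C)C(=O)O[C@@H]2[C@H]1C(=C)C(=O)O | target

Total step count: 13. Longest linear sequence: 13 steps (from 1).

**Steps most likely to fail**

Step 8.
- What may go wrong: the organolithium may deprotonate the anhydride or add twice. At the free aldehyde stage, acid may move the isopropenyl double bond into conjugation or erode C5. The aldol may dehydrate. C7 may equilibrate towards the cis-fused lactone.
- Fallback: it sets out from 10 and returns at 16, and it makes the two bonds separately under kinetic control. The organolithium from 10 is acylated with tert-butyl 4-[methoxy(methyl)amino]-4-oxobutanoate (Weinreb ketone synthesis), and the tert-butyl keto ester acetal F1 is isolated. Pyridinium p-toluenesulfonate in wet acetone gives the tert-butyl keto aldehyde ester F2. Treatment with (c-C6H11)2BCl and Et3N at −78 °C forms the less hindered C7 boron enolate, which closes by an intramolecular boron aldol through a closed transition state to the tert-butyl hydroxy keto ester F3. CF3CO2H then cleaves the tert-butyl ester and lactonises to 16.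

Step 4.
- What may go wrong: facial selectivity may be incomplete. The E(O) geometry may be lost during γ-deprotonation of the conjugated ester. The amine may slowly be quaternised by the allylic chloride.
- Fallback: it sets out from 5 and returns at 7. Deprotonation with LiN(i-Pr)2 and kinetic protonation gives the deconjugated ester (E)-4-chloro-3-methylbut-2-en-1-yl 3-methylbut-3-enoate F4. Its α-deprotonation with LiN(i-Pr)2 and Me3SiCl in THF gives the E(O) silyl ketene acetal as for simple alkanoates, and a classical Ireland–Claisen rearrangement then gives the racemic acid, that is 7 together with the enantiomeric acid F5. Crystallisation of the 1-phenylethylammonium salt of 7 F6 (amine enantiomer selected to give the less soluble salt with 7), followed by acidification, returns 7 (classical resolution).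

Step 12.
- What may go wrong: the tertiary allylic C5–H may be abstracted in competition. The reaction may stop at the allylic alcohol. The tiglate methyl groups may be attacked on heating.
- Fallback: it sets out from 22 and returns at 23. Ene-type allylic chlorination of the isopropenyl group with Ca(OCl)2 and solid CO2 in CH2Cl2–H2O gives the 15-chloride F7. N-methylmorpholine N-oxide in MeCN then oxidises F7 to the enal 23 (Ganem oxidation).

**Further compounds**
F1 | step 8 | tert-butyl keto ester acetal (tert-butyl ester of 13) | C=C[C@](C)(CC(=O)CCC(=O)OC(C)(C)C)[C@H](C(C)=C)C(OC)OC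
F2 | step 8 | tert-butyl keto aldehyde ester (tert-butyl ester of 14) | C=C[C@](C)(CC(=O)CCC(=O)OC(C)(C)C)[C@H](C(C)=C)C=O
F3 | step 8 | tert-butyl hydroxy keto ester (tert-butyl ester of 15) | C=C[C@]1(C)CC(=O)[C@@H](CC(=O)OC(C)(C)C)[C@H](O)[C@H]1C(C)=C
F4 | step 4 | (E)-4-chloro-3-methylbut-2-en-1-yl 3-methylbut-3-enoate | ClC/C(C)=C/COC(=O)CC(C)=C
F5 | step 4 | (2R,3R)-3-(chloromethyl)-3-methyl-2-(prop-1-en-2-yl)pent-4-enoic acid | C=C[C@@](C)(CCl)[C@@H](C(C)=C)C(=O)O
F6 | step 4 | 1-phenylethylammonium salt of 7 (one amine enantiomer, drawn without its configuration) | C=C[C@](C)(CCl)[C@H](C(C)=C)C(=O)[O-].CC([NH3+])c1ccccc1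
F7 | step 12 | 15-chloro-8β-tigloyloxyelema-1,3,11(13)-trien-12,6α-olide | C=C[C@]1(C)C[C@@H](OC(=O)/C(C)=C/C)[C@H]2C(=C)C(=O)O[C@@H]2[C@H]1C(=C)CCl
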